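**Strategy.** The target is cut back to a cis-fused octalin enedione made in one operation from 2,6-dimethyl-1,4-benzoquinone and 4-methylpenta-1,3-diene. Ring B (C5–C10) is the quinone: its methyls become C20 on C10 and C17 on C8, its carbonyls become the C6 oxygen and a C9 handle for the side chain, and its spare C7=C8 bond is the site of later oxygenation. The diene supplies ring A (C1–C4) with the C4 gem-dimethyl group. A chiral oxazaborolidinium-catalysed [4+2] cycloaddition forms C1–C10 and C4–C5, closes ring A and fixes the quaternary C10 stereocentre, from which every other stereocentre is relayed.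

Key step: step 1

Remark: atom numbers follow the labdane skeleton (C17 on C8, C18/C19 on C4, C20 on C10); β is the face of the C20 methyl.

Remark: the catalyst antipode in step 1 is assigned from the usual binding picture of these cations (quinone α-C–H···O contact, aryl group screening the rear face). Both antipodes of α,α-diphenylprolinol are commercial, so the sense is checked on the first batch of 3 and the catalyst exchanged for its mirror image if needed, with no other change.

**Step 1**
Reactants: 1 2,6-dimethyl-1,4-benzoquinone; 2 4-methylpenta-1,3-diene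
Product: 3 (4aR,8aS)-2,5,5,8a-tetramethyl-4a,5,8,8a-tetrahydronaphthalene-1,4-dione (cis-fused; C5–H and C20 both β)
Conditions: (R)-1-(2-methylphenyl)-3,3-diphenyltetrahydro-1H,3H-pyrrolo[1,2-c][1,3,2]oxazaborole (20 mol%), HNTf2 (18 mol%), 2 (3 equiv), CH2Cl2, −78 → −40 °C
Reagents that add atoms: none
Why: The protonated oxazaborolidine should bind the more basic, less hindered C6 carbonyl of 1 on the lone pair syn to C5–H, which makes the methyl-bearing β-carbon (future C10) the most electrophilic site, so the asynchronous Lewis-acid-catalysed Diels–Alder reaction pairs it with the unsubstituted, most nucleophilic terminus of 2 (C1) while the CMe2 terminus (C4) closes onto C5. The closest known reaction type is the oxazaborolidinium-catalysed enantioselective [4+2] cycloaddition of 1,3-dienes to alkyl-substituted 1,4-benzoquinones. Ring A is closed as a cyclohexene by the suprafacial [4πs+2πs] addition itself, both new σ-bonds (C1–C10 and C4–C5) arriving on one face of the quinone C=C, hence the cis junction. C10 is set by the catalyst, whose aryl group should screen one face of the bound quinone so that the diene enters on the α face (Si at C10, Re at C5); C5 follows from the suprafacial addition and is corrected in step 3. Only regio- and enantiofacial selectivity are needed: the two quinone C=C bonds are equivalent, the diene termini carry no stereogenic substituents so endo/exo is moot, and regiochemistry is secured by the methyl pattern of 1 together with carbonyl coordination at C6.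

**Step 2**
Reactants: 3 cis-fused adduct
Product: 4 (4aR,8aS)-2,5,5,8a-tetramethyl-4a,5,6,7,8,8a-hexahydronaphthalene-1,4-dione (cis-fused, ring A saturated)
Conditions: H2 (1 atm), RhCl(PPh3)3 (5 mol%), toluene/EtOH, rt
Reagents that add atoms: none
Why: Homogeneous catalytic hydrogenation with RhCl(PPh3)3 should reduce the cis-disubstituted C2=C3 bond of ring A and spare the trisubstituted, electron-poor C7=C8 bond, since this catalyst discriminates strongly by degree of substitution; no stereocentre is formed.

**Step 3**
Reactants: 4 cis-fused enedione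
Product: 5 (4aS,8aS)-2,5,5,8a-tetramethyl-4a,5,6,7,8,8a-hexahydronaphthalene-1,4-dione (trans-fused; C5–H α, C20 β)
Conditions: DBU (0.2 equiv), toluene, rt → 50 °C
Reagents that add atoms: none
Why: Base-catalysed epimerisation through the C5/C6 enolate should equilibrate C5 to the trans-fused decalin, the stable arrangement of 10-methyl-6-oxodecalins, so that C5–H ends α, anti to the C10 methyl.

**Step 4**
Reactants: 5 trans-fused enedione
Product: 6 (4R,4aS,8aS)-4-hydroxy-2,5,5,8a-tetramethyl-4a,5,6,7,8,8a-hexahydronaphthalen-1(4H)-one (6β-hydroxy-7-en-9-one)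
Conditions: NaBH4 (1.0 equiv), CeCl3·7H2O, MeOH, −78 °C
Reagents that add atoms: none
Why: Luche reduction should deliver hydride 1,2 to the less hindered C6 carbonyl (C9 is flanked by quaternary C10 and the C8 methyl) from the α face, the β face being screened by the syn-axial C10 and C4β methyls, to give the 6β-alcohol; this masks C6, whose configuration is set again in step 12.

**Step 5**
Reactants: 6 6β-hydroxy enone
Product: 7 drima-7,9(11)-dien-6β-ol (trans-decalin, 5α-H, 10β-CH3, exocyclic CH2 on C9, C7=C8, 6β-OH)
Conditions: Ph3PCH3Br (4 equiv), KOtBu (3.8 equiv), toluene, 0 → 80 °C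
Reagents that add atoms: methyltriphenylphosphonium bromide, C[P+](c1ccccc1)(c1ccccc1)c1ccccc1.[Br-]
Why: Wittig methylenation should convert the hindered C9 enone carbonyl into the exocyclic methylene that carries C11, the excess ylide merely deprotonating the free hydroxyl; no stereocentre is formed.

**Step 6**
Reactants: 8 prop-2-yn-1-ol
Product: 10 (E)-3-iodo-2-methylprop-2-en-1-ol, via alkenylalane 9 (not isolated)
Conditions: Me3Al (3 equiv), Cp2ZrCl2 (0.25 equiv), CH2Cl2, 0 °C → rt; then I2, THF, −30 °C; aq. K2CO3
Reagents that add atoms: trimethylaluminium, C[Al](C)C; iodine, II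
Why: Zirconium-catalysed carboalumination (Negishi) should add methyl and aluminium syn across the alkyne with methyl on the internal carbon, and iodinolysis with retention then gives the (E)-vinyl iodide.

**Step 7**
Reactants: 10 (E)-3-iodo-2-methylprop-2-en-1-ol
Product: 11 (E)-3-iodo-2-methylprop-2-enal
Conditions: MnO2 (10 equiv), CH2Cl2, rt
Reagents that add atoms: none
Why: Allylic oxidation with MnO2 should give the enal without touching the vinyl iodide or its geometry.

**Step 8**
Reactants: 11 (E)-3-iodo-2-methylprop-2-enal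
Product: 12 (E)-1-iodo-2-methylbuta-1,3-diene (volatile; kept as a cold ethereal solution in the dark)
Conditions: Ph3PCH3Br, KOtBu, Et2O, −78 → 0 °C
Reagents that add atoms: methyltriphenylphosphonium bromide, C[P+](c1ccccc1)(c1ccccc1)c1ccccc1.[Br-]
Why: Wittig methylenation of the aldehyde should build the terminal vinyl group and leave the (E)-iodoalkene intact.

**Step 9**
Reactants: 7 drima-7,9(11)-dien-6β-ol; 12 (E)-1-iodo-2-methylbuta-1,3-diene
Product: 14 (12E)-labda-7,12,14-trien-6β-ol, via alkylborane 13 (not isolated)
Conditions: 9-BBN (2.2 equiv), THF, 0 °C → rt; then 12, PdCl2(dppf) (5 mol%), AsPh3, Cs2CO3, DMF/H2O, rt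
Reagents that add atoms: none
Why: Hydroboration with 9-BBN should place boron on the terminal C11 of the exocyclic alkene and hydrogen on C9 from the α face, opposite the axial C10 methyl (9α-H, side chain β and equatorial), and the B-alkyl Suzuki–Miyaura coupling then joins C11 to C12 with retention of the (E) geometry of 12.

**Step 10**
Reactants: 14 (12E)-labda-7,12,14-trien-6β-ol
Product: 15 (12E)-labda-7,12,14-trien-6-one
Conditions: Dess–Martin periodinane, NaHCO3, CH2Cl2, 0 °C → rt
Reagents that add atoms: none
Why: Dess–Martin oxidation should return the allylic C6 alcohol to the enone, which singles out C7=C8 for nucleophilic oxidation while the side-chain diene stays inert.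

**Step 11**
Reactants: 15 (12E)-labda-7,12,14-trien-6-one
Product: 16 (12E)-7α,8α-epoxylabda-12,14-dien-6-one
Conditions: 30% H2O2, NaOH (cat.), MeOH, 0 °C
Reagents that add atoms: hydrogen peroxide, OO
Why: Weitz–Scheffer (nucleophilic) epoxidation should occur only at the enone C7=C8 bond, not at the electron-rich diene, and from the α face anti to the C10 methyl, which sets C8 (oxygen α, methyl β) and places the C7 oxygen α.

**Step 12**
Reactants: 16 (12E)-7α,8α-epoxylabda-12,14-dien-6-one
Product: 17 (12E)-7α,8α-epoxylabda-12,14-dien-6β-ol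
Conditions: NaBH4, MeOH, −20 °C
Reagents that add atoms: none
Why: Borohydride reduction of the ketone should take place from the α face (β face blocked by the syn-axial C10 and C4β methyls) and give the axial 6β-alcohol trans to the epoxide.

**Step 13**
Reactants: 17 (12E)-7α,8α-epoxylabda-12,14-dien-6β-ol
Product: 19 (12E)-labda-12,14-diene-6β,7β,8α-triol, via cyclic carbonate 18 (not isolated)
Conditions: CO2 (1 atm), Cs2CO3 (0.5 equiv), DMF, 3 Å MS, 45 °C; then K2CO3, MeOH, rt
Reagents that add atoms: carbon dioxide, O=C=O
Why: In this carbon dioxide-mediated intramolecular epoxide opening the 6β-alkoxide is carboxylated and the carbonate oxygen, held anti to the C7–O bond, should attack C7 from the β face (5-exo SN2, inversion) to give the cis-6β,7β-cyclic carbonate with the tertiary 8α-hydroxyl untouched, after which methanolysis releases the triol.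

**Step 14**
Reactants: 19 (12E)-labda-12,14-diene-6β,7β,8α-triol
Product: 20 (12E)-7β-acetoxylabda-12,14-diene-6β,8α-diol (CNP0225877.1)
Conditions: Ac2O (1.2 equiv), pyridine, 0 °C → rt
Reagents that add atoms: acetic anhydride, CC(=O)OC(C)=O
Why: Acyl transfer should occur at the equatorial secondary 7β-hydroxyl only, because the 6β-hydroxyl is axial and flanked by the syn-axial C10 and C4β methyls and the C8 hydroxyl is tertiary.

**Compound list**
1 | 2,6-dimethyl-1,4-benzoquinone | CC1=CC(=O)C=C(C)C1=O | starting material
2 | 4-methylpenta-1,3-diene | C=CC=C(C)C | starting material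
3 | (4aR,8aS)-2,5,5,8a-tetramethyl-4a,5,8,8a-tetrahydronaphthalene-1,4-dione (cis-fused adduct) | O=C1C(C)=CC(=O)[C@@H]2C(C)(C)C=CC[C@@]21C | intermediate
4 | (4aR,8aS)-2,5,5,8a-tetramethyl-4a,5,6,7,8,8a-hexahydronaphthalene-1,4-dione (cis-fused) | O=C1C(C)=CC(=O)[C@@H]2C(C)(C)CCC[C@@]21C | intermediate
5 | (4aS,8aS)-2,5,5,8a-tetramethyl-4a,5,6,7,8,8a-hexahydronaphthalene-1,4-dione (trans-fused) | O=C1C(C)=CC(=O)[C@H]2C(C)(C)CCC[C@@]21C | intermediate
6 | (4R,4aS,8aS)-4-hydroxy-2,5,5,8a-tetramethyl-4a,5,6,7,8,8a-hexahydronaphthalen-1(4H)-one | O=C1C(C)=C[C@@H](O)[C@H]2C(C)(C)CCC[C@@]21C | intermediate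
7 | drima-7,9(11)-dien-6β-ol | C=C1C(C)=C[C@@H](O)[C@H]2C(C)(C)CCC[C@@]21C | intermediate
8 | prop-2-yn-1-ol | C#CCO | starting material
9 | (E)-[3-(dimethylaluminooxy)-2-methylprop-1-enyl]dimethylalane | C[Al](C)/C=C(\C)CO[Al](C)C | intermediate (not isolated)
10 | (E)-3-iodo-2-methylprop-2-en-1-ol | OC/C(C)=C/I | intermediate
11 | (E)-3-iodo-2-methylprop-2-enal | O=C/C(C)=C/I | intermediate
12 | (E)-1-iodo-2-methylbuta-1,3-diene | C=C/C(C)=C/I | intermediate
13 | 9-[6β-(9-borabicyclo[3.3.1]nonan-9-yloxy)drim-7-en-11-yl]-9-borabicyclo[3.3.1]nonane | C1CCC2CCCC1B2C[C@H]1C(C)=C[C@@H](OB3C4CCCC3CCC4)[C@H]3C(C)(C)CCC[C@@]31C | intermediate (not isolated)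
14 | (12E)-labda-7,12,14-trien-6β-ol | C=C/C(C)=C/C[C@H]1C(C)=C[C@@H](O)[C@H]2C(C)(C)CCC[C@@]21C | intermediate
15 | (12E)-labda-7,12,14-trien-6-one | C=C/C(C)=C/C[C@H]1C(C)=CC(=O)[C@H]2C(C)(C)CCC[C@@]21C | intermediate
16 | (12E)-7α,8α-epoxylabda-12,14-dien-6-one | C=C/C(C)=C/C[C@H]1[C@]2(C)O[C@@H]2C(=O)[C@H]3C(C)(C)CCC[C@@]31C | intermediate
17 | (12E)-7α,8α-epoxylabda-12,14-dien-6β-ol | C=C/C(C)=C/C[C@H]1[C@]2(C)O[C@@H]2[C@@H](O)[C@H]3C(C)(C)CCC[C@@]31C | intermediate
18 | (12E)-8α-hydroxylabda-12,14-diene-6β,7β-diyl carbonate | C=C/C(C)=C/C[C@H]1[C@](C)(O)[C@H]2OC(=O)O[C@H]2[C@H]3C(C)(C)CCC[C@@]31C | intermediate (not isolated)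
19 | (12E)-labda-12,14-diene-6β,7β,8α-triol | C=C/C(C)=C/C[C@H]1[C@](C)(O)[C@@H](O)[C@@H](O)[C@H]2C(C)(C)CCC[C@@]21C | intermediate
20 | (12E)-7β-acetoxylabda-12,14-diene-6β,8α-diol | C=C/C(C)=C/C[C@H]1[C@](C)(O)[C@@H](OC(C)=O)[C@@H](O)[C@H]2C(C)(C)CCC[C@@]21C | target

**Count and risk**
Total step count: 14. Longest linear sequence: 11 steps (steps 1–5 and 9–14); steps 6–8 prepare the coupling partner.

Step 1. The cycloaddition may stall or lose enantiofacial discrimination: the Z-methyl group of 2 disfavours the s-cis conformer, and the strongly acidic catalyst can oligomerise the diene instead. Fallback: from 1 and 2 the racemic adduct is made with an achiral promoter (BF3·OEt2, CH2Cl2, −78 °C, or 12 kbar without promoter). The enantiomers are then separated by preparative chromatography on a chiral stationary phase. The wanted antipode is 3, which re-enters the route at step 2, and the mirror-image adduct (4aS,8aR)-2,5,5,8a-tetramethyl-4a,5,8,8a-tetrahydronaphthalene-1,4-dione F1 is set aside.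

Step 13. The intramolecular opening may fail through slow displacement at the hindered C7, or through epoxide migration (Payne rearrangement) followed by attack from the wrong face. Fallback: from epoxy ketone 16, SmI2 (THF/MeOH, −90 °C) cleaves the C7–O bond to give the β-hydroxy ketone (12E)-8α-hydroxylabda-12,14-dien-6-one F4. Its kinetic C7 enolate (LiN(SiMe3)2, 2.2 equiv, −78 °C) is hydroxylated with 2-(phenylsulfonyl)-3-phenyloxaziridine on the axial α face to give (12E)-7α,8α-dihydroxylabda-12,14-dien-6-one F5. A Mitsunobu reaction with acetic acid (PPh3, DIAD) inverts C7 to (12E)-7β-acetoxy-8α-hydroxylabda-12,14-dien-6-one F6. Reduction with NaBH4/CeCl3·7H2O from the α face then gives 20 directly.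

Step 9. Transmetalation of the hindered, β-branched alkylborane may be slow, so that protodeboronation and decay of the volatile, light-sensitive dienyl iodide outrun the coupling. Fallback: borane 13, made from 7 as before, is coupled under the same palladium catalysis with the robust iodo alcohol 10 to give (12E)-15-norlabda-7,12-diene-6β,14-diol F2. Dess–Martin periodinane oxidises both allylic alcohols to (12E)-6-oxo-15-norlabda-7,12-dien-14-al F3. One equivalent of methylenetriphenylphosphorane at −78 °C then methylenates only the aldehyde, which returns the route at 15.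

**Further compounds**
F1 | step 1 | (4aS,8aR)-2,5,5,8a-tetramethyl-4a,5,8,8a-tetrahydronaphthalene-1,4-dione | O=C1C(C)=CC(=O)[C@H]2C(C)(C)C=CC[C@]21C
F2 | step 9 | (12E)-15-norlabda-7,12-diene-6β,14-diol | OC/C(C)=C/C[C@H]1C(C)=C[C@@H](O)[C@H]2C(C)(C)CCC[C@@]21C
F3 | step 9 | (12E)-6-oxo-15-norlabda-7,12-dien-14-al | O=C/C(C)=C/C[C@H]1C(C)=CC(=O)[C@H]2C(C)(C)CCC[C@@]21C
F4 | step 13 | (12E)-8α-hydroxylabda-12,14-dien-6-one | C=C/C(C)=C/C[C@H]1[C@](C)(O)CC(=O)[C@H]2C(C)(C)CCC[C@@]21C
F5 | step 13 | (12E)-7α,8α-dihydroxylabda-12,14-dien-6-one | C=C/C(C)=C/C[C@H]1[C@](C)(O)[C@H](O)C(=O)[C@H]2C(C)(C)CCC[C@@]21C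
F6 | step 13 | (12E)-7β-acetoxy-8α-hydroxylabda-12,14-dien-6-one | C=C/C(C)=C/C[C@H]1[C@](C)(O)[C@@H](OC(C)=O)C(=O)[C@H]2C(C)(C)CCC[C@@]21C
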